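The C3–N1' bond between the two indoles is never made by coupling: N1' enters as the 3-amino nitrogen of an N-sulfonylated 6-prenylindole, and the pyrrole ring of the N-linked indole (N1', C2', C3', C3a', C7a') is built onto it. The feature exploited is that the C6' prenyl group lies on C5, on the mirror plane of a cyclohexane-1,3-dione, so either carbonyl may become C7a'. One three-component condensation of the aminoindole, 5-prenylcyclohexane-1,3-dione and chloroacetaldehyde forms N1'–C7a', C3a'–C3' and N1'–C2' and gives a 4-oxotetrahydroindole; reduction, dehydration, dehydrogenation and desulfonylation then deliver the target.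

Key step: step 7

Remark: primed locants belong to the N-linked indole and prenyl means 3-methylbut-2-en-1-yl; the target is achiral, so every intermediate with an sp3 stereocentre in the ring under construction is carried as a racemate or diastereomer mixture, all such centres being erased on aromatisation.

Step 1
Reactants: 1 1-bromo-3,5-dimethoxybenzene; 2 prenyl bromide
Product: 4 1,3-dimethoxy-5-(3-methylbut-2-enyl)benzene, via 3,5-dimethoxyphenylmagnesium bromide 3 (not isolated)
Conditions: Mg, I2 (cat.), THF, reflux; then 2, Li2CuCl4 (3 mol%), THF, −10 °C → rt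
Reagents that add atoms: none
Why: Grignard formation followed by copper-catalysed coupling with a primary allylic bromide should deliver the aryl group to the unhindered CH2 terminus (SN2, α-attack) and not to the tertiary γ-carbon, giving the linear prenyl arene.

Step 2
Reactants: 4 1,3-dimethoxy-5-(3-methylbut-2-enyl)benzene
Product: 6 5-(3-methylbut-2-enyl)cyclohexane-1,3-dione, via 1,5-dimethoxy-3-prenylcyclohexa-1,4-diene 5 (not isolated)
Conditions: Li, t-BuOH, NH3(l)/THF, −78 °C; NH3 evaporated; then 1 M HCl, THF, 0 °C → rt
Reagents that add atoms: water, O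
Why: Birch reduction should place the two new hydrogens on the carbon between the methoxy groups and on the prenyl-bearing carbon, so that both methoxy groups stay on double bonds; the isolated trisubstituted alkene is inert to the dissolving metal (t-BuOH keeps the medium from becoming basic enough to migrate it), and dilute acid then hydrolyses both enol ethers to the 1,3-dione.

Step 3
Reactants: 7 6-bromoindole
Product: 8 6-bromo-1-(phenylsulfonyl)indole
Conditions: PhSO2Cl, NaOH (powdered), Bu4NHSO4 (cat.), CH2Cl2, 0 °C → rt
Reagents that add atoms: benzenesulfonyl chloride, O=S(=O)(Cl)c1ccccc1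
Why: Phase-transfer N-sulfonylation of the indolide anion is routine, and the electron-withdrawing group both steers the coming nitration to C3 and will later stabilise the 3-aminoindole.

Step 4
Reactants: 8 6-bromo-1-(phenylsulfonyl)indole
Product: 9 6-bromo-3-nitro-1-(phenylsulfonyl)indole
Conditions: HNO3 (90%), Ac2O, −70 °C → rt
Reagents that add atoms: nitric acid (delivered as acetyl nitrate), O[N+](=O)[O-]
Why: Electrophilic aromatic nitration with acetyl nitrate should occur at C3, the most nucleophilic position of an N-sulfonylindole, and is placed before the acid- and oxidant-sensitive prenyl group is introduced.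

Step 5
Reactants: 9 6-bromo-3-nitro-1-(phenylsulfonyl)indole; 10 tributyl(3-methylbut-2-enyl)stannane
Product: 11 3-nitro-1-(phenylsulfonyl)-6-(3-methylbut-2-enyl)indole
Conditions: Pd(PPh3)4 (5 mol%), toluene, 100 °C
Reagents that add atoms: none
Why: In this Stille coupling zerovalent palladium inserts into the electron-poor C6–Br bond, the prenyl group is transferred from tin and reductive elimination at the less hindered CH2 terminus should give the linear prenyl arene, while the neutral, base-free medium spares the electrophilic C2 and the labile N–S bond of the 3-nitroindole.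

Step 6
Reactants: 11 3-nitro-1-(phenylsulfonyl)-6-(3-methylbut-2-enyl)indole
Product: 12 3-amino-1-(phenylsulfonyl)-6-(3-methylbut-2-enyl)indole
Conditions: Zn dust, AcOH, THF, 0 °C → rt; used crude the same day
Reagents that add atoms: none
Why: Zinc in acetic acid reduces the aromatic nitro group to the amine by stepwise electron transfer (dissolving-metal nitro reduction) without touching the trisubstituted alkene or the N–S bond, and the sulfonyl group keeps the electron-rich 3-aminoindole from air oxidation long enough for immediate use.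

Step 7
Reactants: 12 3-amino-1-(phenylsulfonyl)-6-(3-methylbut-2-enyl)indole; 6 5-(3-methylbut-2-enyl)cyclohexane-1,3-dione; 13 chloroacetaldehyde
Product: 17 1-[1-(phenylsulfonyl)-6-prenylindol-3-yl]-6-prenyl-6,7-dihydro-1H-indol-4(5H)-one (racemic), via enaminone 14 (not isolated), via chlorohydrin 15 (not isolated), via hydroxypyrroline 16 (not isolated)
Conditions: 12 + 6, AcOH (10 mol%), EtOH, 50 °C; then 13 (50% aq.), NaHCO3, rt → 70 °C
Reagents that add atoms: none
Why: Under mild acid the amine condenses with one carbonyl of 6 to give vinylogous amide 14 (N1'–C7a'); its nucleophilic α-carbon then adds to the aldehyde of 13 (C3a'–C3') to give chlorohydrin 15, the N–H nitrogen displaces chloride (N1'–C2') to give hydroxypyrroline 16, and loss of water aromatises the pyrrole. The closest known reaction type is the Hantzsch/Feist–Benary-type annulation of cyclic enaminones with α-halo carbonyl compounds to 4-oxo-4,5,6,7-tetrahydroindoles. The one new ring, the pyrrole ring of the N-linked indole, closes in 5-exo-tet mode by SN2 displacement at C2'. C6' becomes a stereocentre only because the two carbonyls end up differentiated; nothing controls it, 17 should form as a racemate, and the centre is erased on aromatisation. Regiochemistry is not an issue because the mirror plane through C2 and C5 of 6 makes its carbonyls interchangeable; what the step does need is closure through nitrogen and not through the enaminone oxygen or through C2 of the aminoindole, which is secured by the better nucleophilicity of N–H in a near-neutral bicarbonate medium (no cation at C3') and by the sulfonyl group, which deactivates indole C2 and stabilises the fresh amine.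

Step 8
Reactants: 17 1-[1-(phenylsulfonyl)-6-prenylindol-3-yl]-6-prenyl-6,7-dihydro-1H-indol-4(5H)-one
Product: 18 1-[1-(phenylsulfonyl)-6-prenylindol-3-yl]-6-prenyl-4,5,6,7-tetrahydro-1H-indol-4-ol (racemic cis/trans mixture)
Conditions: NaBH4, THF/MeOH, 0 → 50 °C
Reagents that add atoms: none
Why: Hydride 1,2-reduction of the ketone (a vinylogous amide, hence the gentle warming) by NaBH4 leaves sulfonamide and alkenes alone; C4' is formed without control as a cis/trans mixture relative to C6', which is acceptable because both centres vanish in step 9.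

Step 9
Reactants: 18 1-[1-(phenylsulfonyl)-6-prenylindol-3-yl]-6-prenyl-4,5,6,7-tetrahydro-1H-indol-4-ol
Product: 20 6-prenyl-1-[1-(phenylsulfonyl)-6-prenylindol-3-yl]-1H-indole, via 6,7-dihydroindole 19 (not isolated)
Conditions: PPTS (cat.), toluene, 50 °C; then DDQ (1.05 equiv), 0 °C
Reagents that add atoms: none
Why: Acid-catalysed E1 dehydration through the pyrrole-stabilised C4' cation gives the 4',5'-alkene 19, and DDQ dehydrogenation (hydride abstraction from C7', then proton loss from C6') is driven by formation of the benzene ring and should be fast enough at 0 °C with one equivalent to leave the prenyl CH2 groups and the sulfonyl-deactivated indole untouched.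

Step 10
Reactants: 20 6-prenyl-1-[1-(phenylsulfonyl)-6-prenylindol-3-yl]-1H-indole
Product: 21 6-(3-methylbut-2-enyl)-3-[6-(3-methylbut-2-enyl)indol-1-yl]-1H-indole (target)
Conditions: Mg turnings, MeOH/THF, rt, ultrasound
Reagents that add atoms: none
Why: Reductive N–S cleavage by electron transfer from magnesium in methanol (Mg/MeOH desulfonylation of an N-sulfonylindole) should free the indole N–H without affecting the isolated alkenes or the C3–N1' bond.

Compound list
1 | 1-bromo-3,5-dimethoxybenzene | COc1cc(Br)cc(OC)c1 | starting material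
2 | prenyl bromide (1-bromo-3-methylbut-2-ene) | CC(C)=CCBr | starting material
3 | 3,5-dimethoxyphenylmagnesium bromide | COc1cc([Mg]Br)cc(OC)c1 | intermediate (not isolated)
4 | 1,3-dimethoxy-5-(3-methylbut-2-enyl)benzene | COc1cc(CC=C(C)C)cc(OC)c1 | intermediate
5 | 1,5-dimethoxy-3-(3-methylbut-2-enyl)cyclohexa-1,4-diene | COC1=CC(CC=C(C)C)C=C(OC)C1 | intermediate (not isolated)
6 | 5-(3-methylbut-2-enyl)cyclohexane-1,3-dione (achiral) | O=C1CC(CC=C(C)C)CC(=O)C1 | intermediate
7 | 6-bromoindole | Brc1ccc2cc[nH]c2c1 | starting material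
8 | 6-bromo-1-(phenylsulfonyl)indole | O=S(=O)(c1ccccc1)n1ccc2ccc(Br)cc21 | intermediate
9 | 6-bromo-3-nitro-1-(phenylsulfonyl)indole | O=[N+]([O-])c1cn(S(=O)(=O)c2ccccc2)c2cc(Br)ccc12 | intermediate
10 | tributyl(3-methylbut-2-enyl)stannane | CCCC[Sn](CCCC)(CCCC)CC=C(C)C | starting material
11 | 3-nitro-1-(phenylsulfonyl)-6-(3-methylbut-2-enyl)indole | CC(C)=CCc1ccc2c([N+](=O)[O-])cn(S(=O)(=O)c3ccccc3)c2c1 | intermediate
12 | 3-amino-1-(phenylsulfonyl)-6-(3-methylbut-2-enyl)indole | Nc1cn(S(=O)(=O)c2ccccc2)c2cc(CC=C(C)C)ccc12 | intermediate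
13 | chloroacetaldehyde | ClCC=O | starting material
14 | 3-{[1-(phenylsulfonyl)-6-prenylindol-3-yl]amino}-5-prenylcyclohex-2-en-1-one (enaminone, racemic) | O=C1C=C(Nc2cn(S(=O)(=O)c3ccccc3)c3cc(CC=C(C)C)ccc23)CC(CC=C(C)C)C1 | intermediate (not isolated)
15 | 2-(2-chloro-1-hydroxyethyl)-3-{[1-(phenylsulfonyl)-6-prenylindol-3-yl]amino}-5-prenylcyclohex-2-en-1-one (chlorohydrin, diastereomer mixture, racemic) | O=C1CC(CC=C(C)C)CC(Nc2cn(S(=O)(=O)c3ccccc3)c3cc(CC=C(C)C)ccc23)=C1C(O)CCl | intermediate (not isolated)
16 | 3-hydroxy-1-[1-(phenylsulfonyl)-6-prenylindol-3-yl]-6-prenyl-2,3,6,7-tetrahydro-1H-indol-4(5H)-one (hydroxypyrroline, diastereomer mixture, racemic) | O=C1CC(CC=C(C)C)CC2=C1C(O)CN2c1cn(S(=O)(=O)c2ccccc2)c2cc(CC=C(C)C)ccc12 | intermediate (not isolated)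
17 | 1-[1-(phenylsulfonyl)-6-prenylindol-3-yl]-6-prenyl-6,7-dihydro-1H-indol-4(5H)-one (racemic) | O=C1CC(CC=C(C)C)Cc2c1ccn2-c1cn(S(=O)(=O)c2ccccc2)c2cc(CC=C(C)C)ccc12 | intermediate
18 | 1-[1-(phenylsulfonyl)-6-prenylindol-3-yl]-6-prenyl-4,5,6,7-tetrahydro-1H-indol-4-ol (racemic cis/trans mixture) | OC1CC(CC=C(C)C)Cc2c1ccn2-c1cn(S(=O)(=O)c2ccccc2)c2cc(CC=C(C)C)ccc12 | intermediate
19 | 1-[1-(phenylsulfonyl)-6-prenylindol-3-yl]-6-prenyl-6,7-dihydro-1H-indole (racemic) | CC(C)=CCC1C=Cc2ccn(-c3cn(S(=O)(=O)c4ccccc4)c4cc(CC=C(C)C)ccc34)c2C1 | intermediate (not isolated)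
20 | 6-prenyl-1-[1-(phenylsulfonyl)-6-prenylindol-3-yl]-1H-indole | CC(C)=CCc1ccc2ccn(-c3cn(S(=O)(=O)c4ccccc4)c4cc(CC=C(C)C)ccc34)c2c1 | intermediate
21 | 6-(3-methylbut-2-enyl)-3-[6-(3-methylbut-2-enyl)indol-1-yl]-1H-indole (achiral) | CC(C)=CCc1ccc2c(-n3ccc4ccc(CC=C(C)C)cc43)c[nH]c2c1 | target

Total step count: 10. Longest linear sequence: 8 steps (from 7 through steps 3–10). The two-step dione branch (steps 1–2) joins at step 7.

Steps most likely to fail

Step 7. The chlorohydrin may close through the enaminone oxygen (furan formation) or through C2 of the aminoindole (six-membered ring), or the amine may oxidise before it is captured. The fallback sets out from 6 and 13 and returns at 17. It stages the annulation in the opposite order. Dione 6 and 13 are first condensed alone under Feist–Benary conditions (NaHCO3, H2O/THF, 0 °C → rt) to 3-hydroxy-6-prenyl-2,3,6,7-tetrahydro-1-benzofuran-4(5H)-one F1, which dilute acid should dehydrate to 6-prenyl-6,7-dihydro-1-benzofuran-4(5H)-one F2. F2 is a stable compound that is then heated with amine 12 (AcOH, EtOH, sealed tube, about 130 °C). Conjugate addition of the amine at C7a opens the furan, and Paal–Knorr-type reclosure onto the liberated aldehyde exchanges the ring oxygen for N1' and should give 17.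

Step 9. Acid may oligomerise the electron-rich vinylpyrrole during dehydration, or the quinone may abstract hydride from a benzylic–allylic CH2 of a prenyl group. The fallback sets out from 17 (step 8 is skipped) and returns at 20. It aromatises at the ketone oxidation level and removes the oxygen afterwards. Sulfinylation of the C5' enolate (KH, methyl benzenesulfinate, THF, rt) should give 5-(phenylsulfinyl)-1-[1-(phenylsulfonyl)-6-prenylindol-3-yl]-6-prenyl-6,7-dihydro-1H-indol-4(5H)-one F3. Thermal syn-elimination of the sulfoxide (toluene, NaHCO3, 110 °C) and tautomerisation should give 1-[1-(phenylsulfonyl)-6-prenylindol-3-yl]-6-prenyl-1H-indol-4-ol F4. Triflation (Tf2O, pyridine, CH2Cl2, 0 °C) gives 1-[1-(phenylsulfonyl)-6-prenylindol-3-yl]-6-prenyl-1H-indol-4-yl trifluoromethanesulfonate F5, and palladium-catalysed formate reduction of the aryl triflate (Pd(OAc)2, dppf, HCO2H, Et3N, DMF, 70 °C) should give 20 without acid or quinone.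

Step 5. The prenyl group may couple through its γ-carbon (allylic transposition to the 1,1-dimethylallyl isomer), or transmetallation from tin may be slow. The fallback sets out from 9 and returns at 11. Stille coupling of 9 with allyltributylstannane (Pd(PPh3)4, toluene, 100 °C), where the two allyl termini are identical, should give 6-allyl-3-nitro-1-(phenylsulfonyl)indole F6. Cross-metathesis of F6 with 2-methylbut-2-ene (second-generation Grubbs catalyst, CH2Cl2/2-methylbut-2-ene, 40 °C) then converts allyl into prenyl and gives 11.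

Further compounds
F1 | step 7 | 3-hydroxy-6-(3-methylbut-2-enyl)-2,3,6,7-tetrahydro-1-benzofuran-4(5H)-one (diastereomer mixture, racemic) | O=C1CC(CC=C(C)C)CC2=C1C(O)CO2
F2 | step 7 | 6-(3-methylbut-2-enyl)-6,7-dihydro-1-benzofuran-4(5H)-one (racemic) | O=C1CC(CC=C(C)C)Cc2occc12
F3 | step 9 | 5-(phenylsulfinyl)-1-[1-(phenylsulfonyl)-6-prenylindol-3-yl]-6-prenyl-6,7-dihydro-1H-indol-4(5H)-one (diastereomer mixture, racemic) | O=C1C(S(=O)c3ccccc3)C(CC=C(C)C)Cc2c1ccn2-c1cn(S(=O)(=O)c2ccccc2)c2cc(CC=C(C)C)ccc12
F4 | step 9 | 1-[1-(phenylsulfonyl)-6-prenylindol-3-yl]-6-prenyl-1H-indol-4-ol | Oc1cc(CC=C(C)C)cc2c1ccn2-c1cn(S(=O)(=O)c2ccccc2)c2cc(CC=C(C)C)ccc12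
F5 | step 9 | 1-[1-(phenylsulfonyl)-6-prenylindol-3-yl]-6-prenyl-1H-indol-4-yl trifluoromethanesulfonate | O=S(=O)(Oc1cc(CC=C(C)C)cc2c1ccn2-c1cn(S(=O)(=O)c2ccccc2)c2cc(CC=C(C)C)ccc12)C(F)(F)F
F6 | step 5 | 6-allyl-3-nitro-1-(phenylsulfonyl)indole | C=CCc1ccc2c([N+](=O)[O-])cn(S(=O)(=O)c3ccccc3)c2c1
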